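Everything rests on building ring A onto a finished, enantiopure ring C. The feature used is O1. It is both the ring C ether oxygen and one of the three ring A oxygens (on C5, C7, C8a). If C5–C8 are grafted onto the C4a=C8a enol-ether bond, the choice between O1 and 5-OH that plagues chalcone closures never arises. One [4+2] addition–aromatisation forms C8–C8a and C4a–C5 and places lavandulyl (C8), prenyl (C6) and both phenols. Its partners are an (S)-5-bromo-2-aryl-2,3-dihydropyran-4-one, ring B masked as electron-poor trichloroethyl carbonates, and a 2-prenyl-4-[(2R)-lavandulyl]-1-methoxy-1,3-bis(trimethylsilyloxy)butadiene.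

Key step: step 12

Assumption: the (S,S)-configured (salen)CrBF4 catalyst is taken to expose the Si face of aldehyde 2 and so give 2S; if the di-ortho-substituted aldehyde responds in the opposite sense, the (R,R)-catalyst is used.

Abbreviation: Ar = 2,4,6-tris[(2,2,2-trichloroethoxy)carbonyloxy]phenyl.

Design points:
- **Ring B protection.** Ring B is carried as three trichloroethyl carbonates.
  - They make the aldehyde electrophilic.
  - They leave C5 of the pyranone as the only site that N-bromosuccinimide can attack. A trialkoxyarene would be brominated first.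
  - They suppress ionisation of the benzylic C2–O1 bond.
  - They tolerate HBr and Me3SiBr, which cleave acetal ethers.
  - They leave reductively, without strong acid or base.
- **Choice of hetero-Diels–Alder catalyst.** A catalyst that works by concerted cycloaddition is chosen, so that no metal aldolate ever sits next to an ortho carbonate, where acyl transfer could occur.
- **Stereodescriptors of the side chain.** The (2R)-lavandulyl side chain of the target corresponds in space to (S)-lavandulol, (S)-lavandulyl iodide and the (6S)-keto ester 19. Only the CIP ranking changes along the route, so the (S)-benzyl auxiliary is required.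
- **By-products of aromatisation.** HBr and methanol would destroy the ketene acetal and protonate O1. They are bound by a hindered pyridine and by molecular sieves.

Step 1
Reactants: 1 2,4,6-trihydroxybenzaldehyde
Product: 2 2,4,6-tris[(2,2,2-trichloroethoxy)carbonyloxy]benzaldehyde
Conditions: Cl3CCH2OCOCl (3.5 equiv), pyridine, CH2Cl2/THF, 0 °C to rt
Reagents that add atoms: 2,2,2-trichloroethyl chloroformate, O=C(Cl)OCC(Cl)(Cl)Cl
Why: Exhaustive O-acylation of phenols with a chloroformate (carbonate formation) is routine, and it turns an electron-rich, sluggish aldehyde into an electrophilic one with a deactivated ring B.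

Step 2
Reactants: 2 2,4,6-tris[(2,2,2-trichloroethoxy)carbonyloxy]benzaldehyde; 3 (E)-1-methoxy-3-(trimethylsilyloxy)buta-1,3-diene (Danishefsky's diene)
Product: 5 (2S)-2-Ar-2,3-dihydro-4H-pyran-4-one, via silyl enol ether cycloadduct 4 (not isolated)
Conditions: [(S,S)-salen]CrBF4 (5 mol %; salen = N,N'-bis(3,5-di-tert-butylsalicylidene)cyclohexane-1,2-diaminate), 4 Å MS, t-BuOMe, −20 °C to rt; then CF3CO2H (cat.), CH2Cl2, 0 °C
Reagents that add atoms: none
Why: The catalytic asymmetric hetero-Diels–Alder reaction of aromatic aldehydes with this diene is established and favours electron-poor aldehydes; the chiral Lewis acid shields one formyl face and sets C2 as S, and acid then expels the methoxy and silyl groups from 4 without ever freeing a benzylic hydroxyl.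

Step 3
Reactants: 5 (2S)-2-Ar-2,3-dihydro-4H-pyran-4-one
Product: 6 (2S)-5-bromo-2-Ar-2,3-dihydro-4H-pyran-4-one
Conditions: N-bromosuccinimide (1.05 equiv), CH2Cl2, 0 °C to rt, dark
Reagents that add atoms: N-bromosuccinimide, O=C1CCC(=O)N1Br
Why: Electrophilic α-bromination of a vinylogous ester (C5 attacks bromine, O1 stabilises the cation, H5 is lost) is known for dihydropyranones; with ring B deactivated, C5 is the only nucleophilic carbon and C2 is untouched.

Step 4
Reactants: 7 (S)-4-benzyloxazolidin-2-one; 8 3-methylbut-2-enoyl chloride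
Product: 10 (S)-4-benzyl-3-(3-methylbut-2-enoyl)oxazolidin-2-one, via lithium oxazolidinide 9 (not isolated)
Conditions: n-BuLi, THF, −78 °C; then 8, −78 to 0 °C
Reagents that add atoms: none
Why: N-acylation of the lithiated Evans auxiliary with an acid chloride is standard, and the absence of an amine base avoids deconjugation through a vinylketene.

Step 5
Reactants: 10 (S)-4-benzyl-3-(3-methylbut-2-enoyl)oxazolidin-2-one; 11 1-bromo-3-methylbut-2-ene (prenyl bromide)
Product: 13 (4S)-4-benzyl-3-[(2S)-5-methyl-2-(prop-1-en-2-yl)hex-4-enoyl]oxazolidin-2-one, via sodium (Z)-dienolate 12 (not isolated)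
Conditions: NaN(SiMe3)2 (1.1 equiv), THF, −78 °C; then 11 (3 equiv), −78 to −30 °C
Reagents that add atoms: none
Why: In this deconjugative Evans alkylation, γ-deprotonation gives the chelated (Z)-dienolate, which is alkylated at the α-carbon on the face away from the benzyl group; this creates the isopropenyl group and sets the future C2'' (S here, identical in space to 2''R in the target).

Step 6
Reactants: 13 (4S)-4-benzyl-3-[(2S)-5-methyl-2-(prop-1-en-2-yl)hex-4-enoyl]oxazolidin-2-one
Product: 14 (S)-lavandulol [(2S)-5-methyl-2-(prop-1-en-2-yl)hex-4-en-1-ol]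
Conditions: LiBH4, MeOH (1.1 equiv), Et2O, 0 °C
Reagents that add atoms: none
Why: Reductive cleavage of the auxiliary with LiBH4/MeOH attacks the exocyclic imide carbonyl and should neither epimerise nor conjugate the β,γ-unsaturated centre.

Step 7
Reactants: 14 (S)-lavandulol
Product: 15 (S)-lavandulyl iodide [(2S)-1-iodo-5-methyl-2-(prop-1-en-2-yl)hex-4-ene]
Conditions: I2, PPh3, imidazole, CH2Cl2, 0 °C to rt, dark
Reagents that add atoms: iodine, [I][I]
Why: The Appel-type iodination displaces the activated primary oxygen by SN2 at CH2 and leaves the neighbouring stereocentre and both alkenes alone.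

Step 8
Reactants: 16 methyl acetoacetate; 11 prenyl bromide
Product: 17 methyl 2-acetyl-5-methylhex-4-enoate (racemic)
Conditions: K2CO3, acetone, reflux (16 in excess)
Reagents that add atoms: none
Why: This is a classical acetoacetic ester C-alkylation with a reactive allylic bromide, and doing it on cheap material keeps the prenylation out of the longest sequence.

Step 9
Reactants: 17 methyl 2-acetyl-5-methylhex-4-enoate; 15 (S)-lavandulyl iodide
Product: 19 methyl (6S)-9-methyl-2-(3-methylbut-2-en-1-yl)-3-oxo-6-(prop-1-en-2-yl)dec-8-enoate (C2 epimers), via sodium lithium dianion 18 (not isolated)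
Conditions: NaH, THF, 0 °C; n-BuLi, 0 °C; then 15 (0.8 equiv), 0 °C to rt; aq. NH4Cl
Reagents that add atoms: none
Why: In the Weiler dianion alkylation the terminal (γ) carbanion is the more reactive site and takes the primary iodide by SN2, forming the future C8–C1'' bond; the epimeric C2 is of no consequence because it becomes sp2.

Step 10
Reactants: 19 methyl (6S)-9-methyl-2-(3-methylbut-2-en-1-yl)-3-oxo-6-(prop-1-en-2-yl)dec-8-enoate
Product: 20 methyl (6S)-9-methyl-2-(3-methylbut-2-en-1-yl)-6-(prop-1-en-2-yl)-3-(trimethylsilyloxy)deca-2,8-dienoate (E/Z mixture)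
Conditions: Me3SiCl (1.8 equiv), Et3N (1.6 equiv), toluene, rt; filtration under argon
Reagents that add atoms: chlorotrimethylsilane, C[Si](C)(C)Cl
Why: O-silylation of the enol of a β-keto ester with Me3SiCl/Et3N is the standard first stage of bis(silyloxy)diene preparation and also works for α-alkylated esters.

Step 11
Reactants: 20 methyl (6S)-9-methyl-2-(3-methylbut-2-en-1-yl)-6-(prop-1-en-2-yl)-3-(trimethylsilyloxy)deca-2,8-dienoate
Product: 22 1-methoxy-2-prenyl-4-[(2R)-lavandulyl]-1,3-bis(trimethylsilyloxy)buta-1,3-diene (mixture of enol ether geometries), via lithium dienolate 21 (not isolated)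
Conditions: LiN(iPr)2 (1.4 equiv), THF, −78 °C; then Me3SiCl (1.6 equiv), −78 °C to rt; hexane, filtration under argon, used crude
Reagents that add atoms: chlorotrimethylsilane, C[Si](C)(C)Cl
Why: Kinetic γ-deprotonation of the β-silyloxy enoate and O-silylation of the extended ester enolate is the standard Chan-type diene synthesis; the vinylogous γ-CH2 is far more acidic than any allylic C–H of the side chains.

Step 12
Reactants: 6 (2S)-5-bromo-2-Ar-2,3-dihydro-4H-pyran-4-one; 22 1-methoxy-2-prenyl-4-[(2R)-lavandulyl]-1,3-bis(trimethylsilyloxy)buta-1,3-diene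
Product: 25 (2S)-5,7-dihydroxy-8-[(2R)-lavandulyl]-6-prenyl-2-Ar-chroman-4-one, via bromo cycloadduct 23 (not isolated), via bis(trimethylsilyl) ether 24 (not isolated)
Conditions: 22 (1.3 equiv), 2,6-di-tert-butyl-4-methylpyridine (1.5 equiv), 4 Å MS, toluene (1 M), 90 °C, sealed tube; then 10% aq. citric acid, THF, 0 °C
Reagents that add atoms: none
Why: Proposed new method: the electron-rich ketene-acetal diene 22 should add across the C4a=C8a bond of 6 in a strongly asynchronous normal-demand Diels–Alder process, its most nucleophilic terminus C8 bonding to C8a (the enone β-carbon, where O1 stabilises developing positive charge) and the dioxygenated carbon C5 then closing onto the bromine-bearing α-carbon C4a, so that ring A is closed as a six-membered carbocycle by intermolecular [4+2] cycloaddition (23). The closest known reaction type is the regiospecific Diels–Alder addition–aromatisation of 1-alkoxy-1,3-bis(silyloxy)dienes with haloquinones, α-halo enones and chromones carrying an acceptor at C3, whereas a 2,3-dihydropyran-4-one has not served as the two-carbon partner. Suprafacial addition leaves Br on C4a and H on C8a cis, so an anti E2 path is closed; instead the doubly allylic C5 acetal should lose methanol toward H8 to give a 5,7-bis(silyloxy)cyclohexa-1,3-diene whose dienylic C4a–Br bond leaves together with H8a (ionisation or syn elimination, the proton going to the hindered pyridine) under the driving force of aromatisation to 24, and cold aqueous citric acid then hydrolyses the two aryl silyl ethers. All four sp3 centres of 23 are erased, no stereocentre is created, and C2 and C2'' are spectators. The step needs orientational selectivity, secured by matched polarity (nucleophilic C8 to the carbon remote from bromine, acetal carbon C5 to the carbon that bears it), and retention of O1 on C8a, secured by excluding Lewis acids, by binding HBr as a sparingly soluble pyridinium salt and methanol in the sieves so that O1 is neither protonated nor silylated, and by a base too weak and hindered to enolise C3. The electron-poor ring B additionally keeps the benzylic C2–O1 bond from ionising at 90 °C.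

Step 13
Reactants: 25 (2S)-5,7-dihydroxy-8-[(2R)-lavandulyl]-6-prenyl-2-Ar-chroman-4-one
Product: 26 CNP0163831.1, (2S)-5,7-dihydroxy-8-[(2R)-lavandulyl]-6-prenyl-2-(2,4,6-trihydroxyphenyl)chroman-4-one
Conditions: Zn dust (activated), THF/AcOH (5:1), 0 °C to rt
Reagents that add atoms: none
Why: Reductive β-elimination of trichloroethyl carbonates by zinc (Troc cleavage) frees the three phenols with loss of 1,1-dichloroethene and CO2 in a weakly acidic medium, where neither base-induced chalcone opening at C2 nor strong-acid chroman formation from the prenyl and lavandulyl alkenes is expected.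

Compound list
1 | 2,4,6-trihydroxybenzaldehyde | O=Cc1c(O)cc(O)cc1O | starting material
2 | 2,4,6-tris[(2,2,2-trichloroethoxy)carbonyloxy]benzaldehyde | O=Cc1c(OC(=O)OCC(Cl)(Cl)Cl)cc(OC(=O)OCC(Cl)(Cl)Cl)cc1OC(=O)OCC(Cl)(Cl)Cl | intermediate
3 | (E)-1-methoxy-3-(trimethylsilyloxy)buta-1,3-diene | CO/C=C/C(=C)O[Si](C)(C)C | starting material
4 | (2S)-2-Ar-6-methoxy-4-(trimethylsilyloxy)-3,6-dihydro-2H-pyran (C6 epimers) | COC1C=C(O[Si](C)(C)C)C[C@@H](c2c(OC(=O)OCC(Cl)(Cl)Cl)cc(OC(=O)OCC(Cl)(Cl)Cl)cc2OC(=O)OCC(Cl)(Cl)Cl)O1 | intermediate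
5 | (2S)-2-Ar-2,3-dihydro-4H-pyran-4-one | O=C1C=CO[C@H](c2c(OC(=O)OCC(Cl)(Cl)Cl)cc(OC(=O)OCC(Cl)(Cl)Cl)cc2OC(=O)OCC(Cl)(Cl)Cl)C1 | intermediate
6 | (2S)-5-bromo-2-Ar-2,3-dihydro-4H-pyran-4-one | O=C1C(Br)=CO[C@H](c2c(OC(=O)OCC(Cl)(Cl)Cl)cc(OC(=O)OCC(Cl)(Cl)Cl)cc2OC(=O)OCC(Cl)(Cl)Cl)C1 | intermediate
7 | (S)-4-benzyloxazolidin-2-one | O=C1N[C@@H](Cc2ccccc2)CO1 | starting material
8 | 3-methylbut-2-enoyl chloride | CC(C)=CC(=O)Cl | starting material
9 | lithium salt of (S)-4-benzyloxazolidin-2-one | [Li+].O=C1[N-][C@@H](Cc2ccccc2)CO1 | intermediate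
10 | (S)-4-benzyl-3-(3-methylbut-2-enoyl)oxazolidin-2-one | CC(C)=CC(=O)N1[C@@H](Cc2ccccc2)COC1=O | intermediate
11 | 1-bromo-3-methylbut-2-ene | CC(C)=CCBr | starting material
12 | sodium (Z)-dienolate of 10 | [Na+].C=C(C)/C=C(\[O-])N1[C@@H](Cc2ccccc2)COC1=O | intermediate
13 | (4S)-4-benzyl-3-[(2S)-5-methyl-2-(prop-1-en-2-yl)hex-4-enoyl]oxazolidin-2-one | C=C(C)[C@H](CC=C(C)C)C(=O)N1[C@@H](Cc2ccccc2)COC1=O | intermediate
14 | (S)-lavandulol | C=C(C)[C@H](CC=C(C)C)CO | intermediate
15 | (S)-lavandulyl iodide | C=C(C)[C@H](CC=C(C)C)CI | intermediate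
16 | methyl acetoacetate | COC(=O)CC(C)=O | starting material
17 | methyl 2-acetyl-5-methylhex-4-enoate (racemic) | COC(=O)C(CC=C(C)C)C(C)=O | intermediate
18 | sodium lithium dianion of 17 | [Na+].[Li+].C=C([O-])C(CC=C(C)C)=C([O-])OC | intermediate
19 | methyl (6S)-9-methyl-2-(3-methylbut-2-en-1-yl)-3-oxo-6-(prop-1-en-2-yl)dec-8-enoate (C2 epimers) | C=C(C)[C@H](CC=C(C)C)CCC(=O)C(CC=C(C)C)C(=O)OC | intermediate
20 | methyl (6S)-9-methyl-2-(3-methylbut-2-en-1-yl)-6-(prop-1-en-2-yl)-3-(trimethylsilyloxy)deca-2,8-dienoate (E/Z) | C=C(C)[C@H](CC=C(C)C)CCC(O[Si](C)(C)C)=C(CC=C(C)C)C(=O)OC | intermediate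
21 | lithium dienolate of 20 | [Li+].C=C(C)[C@H](CC=C(C)C)CC=C(O[Si](C)(C)C)C(CC=C(C)C)=C([O-])OC | intermediate
22 | 1-methoxy-2-prenyl-4-[(2R)-lavandulyl]-1,3-bis(trimethylsilyloxy)buta-1,3-diene (geometry mixture) | C=C(C)[C@H](CC=C(C)C)CC=C(O[Si](C)(C)C)C(CC=C(C)C)=C(OC)O[Si](C)(C)C | intermediate
23 | (2S)-4a-bromo-5-methoxy-5,7-bis(trimethylsilyloxy)-8-[(2R)-lavandulyl]-6-prenyl-2-Ar-2,3,4a,5,8,8a-hexahydrochromen-4-one (new centres undefined) | C=C(C)[C@H](CC=C(C)C)CC1C(O[Si](C)(C)C)=C(CC=C(C)C)C(OC)(O[Si](C)(C)C)C2(Br)C(=O)C[C@@H](c3c(OC(=O)OCC(Cl)(Cl)Cl)cc(OC(=O)OCC(Cl)(Cl)Cl)cc3OC(=O)OCC(Cl)(Cl)Cl)OC12 | intermediate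
24 | (2S)-8-[(2R)-lavandulyl]-6-prenyl-5,7-bis(trimethylsilyloxy)-2-Ar-chroman-4-one | C=C(C)[C@H](CC=C(C)C)Cc1c(O[Si](C)(C)C)c(CC=C(C)C)c(O[Si](C)(C)C)c2c1O[C@H](c1c(OC(=O)OCC(Cl)(Cl)Cl)cc(OC(=O)OCC(Cl)(Cl)Cl)cc1OC(=O)OCC(Cl)(Cl)Cl)CC2=O | intermediate
25 | (2S)-5,7-dihydroxy-8-[(2R)-lavandulyl]-6-prenyl-2-Ar-chroman-4-one | C=C(C)[C@H](CC=C(C)C)Cc1c(O)c(CC=C(C)C)c(O)c2c1O[C@H](c1c(OC(=O)OCC(Cl)(Cl)Cl)cc(OC(=O)OCC(Cl)(Cl)Cl)cc1OC(=O)OCC(Cl)(Cl)Cl)CC2=O | intermediate
26 | CNP0163831.1, (2S)-5,7-dihydroxy-8-[(2R)-lavandulyl]-6-prenyl-2-(2,4,6-trihydroxyphenyl)chroman-4-one | C=C(C)[C@H](CC=C(C)C)Cc1c(O)c(CC=C(C)C)c(O)c2c1O[C@H](c1c(O)cc(O)cc1O)CC2=O | target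

Total step count: 13. Longest linear sequence: 9 steps (4, 5, 6, 7, 9, 10, 11, 12, 13).

Steps most likely to fail

**1. Step 12.**
- The push–pull bromo enone may add too slowly to the crowded pentasubstituted diene, which meanwhile decays by protonation or silyl migration.
- After the C8–C8a bond has formed, O1 may be expelled from C8a, opening ring C and aromatising with the wrong oxygen pattern.
- The cis arrangement of Br and H8a may retard loss of HBr. The C5 acetal would then collapse first, and the resulting doubly activated bromide could pass electrophilic bromine to the side-chain alkenes.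

The fallback sets out from 5 and returns at 25. It exchanges the leaving group for one that departs by a thermal syn elimination. This uses the known behaviour of α-sulfinyl enones, sulfinylquinones and 3-sulfinylchromones as acetylene-equivalent dienophiles. Benzenesulfenyl chloride (CH2Cl2, −78 °C, then Et3N) should sulfenylate the vinylogous ester to (2S)-5-(phenylsulfanyl)-2-Ar-2,3-dihydro-4H-pyran-4-one F1. One equivalent of mCPBA at −78 °C should then give (2S)-5-(phenylsulfinyl)-2-Ar-2,3-dihydro-4H-pyran-4-one F2; either sulfur epimer serves. Heating F2 with 22 in toluene at 80 °C over CaCO3 should give the sulfinyl cycloadduct F3. In F3 the sulfinyl oxygen lies cis to H8a, so benzenesulfenic acid leaves by a concerted Ei process without acid, base or halogen. O1 is then vinylic and cannot depart. Methanol is lost as from an alkyne adduct to give 24, and the citric acid work-up gives 25.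

**2. Step 2.** The two ortho carbonates may hinder binding of the aldehyde to the catalyst, which would lead to poor turnover or poor facial selectivity. The fallback sets out from 2 (with 3) and returns at 5, replacing asymmetric catalysis by resolution. The ZnCl2-promoted concerted hetero-Diels–Alder reaction in THF, followed by CF3CO2H, should give racemic 2-Ar-2,3-dihydro-4H-pyran-4-one F4. Preparative chromatography on an amylose carbamate chiral phase separates this into 5 and (2R)-2-Ar-2,3-dihydro-4H-pyran-4-one F5, which is set aside.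

**3. Step 9.** The strongly basic dianion may remove the allylic β-hydrogen of the β-branched iodide, so that E2 elimination to a conjugated diene competes with substitution. The fallback sets out from 15 and returns at 19, using a soft enolate in the classical acetoacetic ester sequence.
- The sodium enolate of 16 (NaH, DMF, 50 °C) is alkylated by 15 to methyl (4R)-2-acetyl-7-methyl-4-(prop-1-en-2-yl)oct-6-enoate F6.
- Krapcho dealkoxycarbonylation (LiCl, wet DMSO, 140 °C) gives (5S)-8-methyl-5-(prop-1-en-2-yl)non-7-en-2-one F7.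
- Carboxylation at the methyl terminus (NaH, dimethyl carbonate, THF, reflux) gives methyl (6S)-9-methyl-3-oxo-6-(prop-1-en-2-yl)dec-8-enoate F8.
- Prenylation with 11 (K2CO3, acetone) gives 19.

Further compounds
F1 | step 12 | (2S)-5-(phenylsulfanyl)-2-Ar-2,3-dihydro-4H-pyran-4-one | O=C1C(Sc2ccccc2)=CO[C@H](c2c(OC(=O)OCC(Cl)(Cl)Cl)cc(OC(=O)OCC(Cl)(Cl)Cl)cc2OC(=O)OCC(Cl)(Cl)Cl)C1
F2 | step 12 | (2S)-5-(phenylsulfinyl)-2-Ar-2,3-dihydro-4H-pyran-4-one (sulfur epimers) | O=C1C(S(=O)c2ccccc2)=CO[C@H](c2c(OC(=O)OCC(Cl)(Cl)Cl)cc(OC(=O)OCC(Cl)(Cl)Cl)cc2OC(=O)OCC(Cl)(Cl)Cl)C1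
F3 | step 12 | sulfinyl cycloadduct, the 4a-(phenylsulfinyl) analogue of 23 | C=C(C)[C@H](CC=C(C)C)CC1C(O[Si](C)(C)C)=C(CC=C(C)C)C(OC)(O[Si](C)(C)C)C2(S(=O)c3ccccc3)C(=O)C[C@@H](c3c(OC(=O)OCC(Cl)(Cl)Cl)cc(OC(=O)OCC(Cl)(Cl)Cl)cc3OC(=O)OCC(Cl)(Cl)Cl)OC12
F4 | step 2 | racemic 2-Ar-2,3-dihydro-4H-pyran-4-one | O=C1C=COC(c2c(OC(=O)OCC(Cl)(Cl)Cl)cc(OC(=O)OCC(Cl)(Cl)Cl)cc2OC(=O)OCC(Cl)(Cl)Cl)C1
F5 | step 2 | (2R)-2-Ar-2,3-dihydro-4H-pyran-4-one | O=C1C=CO[C@@H](c2c(OC(=O)OCC(Cl)(Cl)Cl)cc(OC(=O)OCC(Cl)(Cl)Cl)cc2OC(=O)OCC(Cl)(Cl)Cl)C1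
F6 | step 9 | methyl (4R)-2-acetyl-7-methyl-4-(prop-1-en-2-yl)oct-6-enoate (C2 epimers) | C=C(C)[C@H](CC=C(C)C)CC(C(C)=O)C(=O)OC
F7 | step 9 | (5S)-8-methyl-5-(prop-1-en-2-yl)non-7-en-2-one | C=C(C)[C@H](CC=C(C)C)CCC(C)=O
F8 | step 9 | methyl (6S)-9-methyl-3-oxo-6-(prop-1-en-2-yl)dec-8-enoate | C=C(C)[C@H](CC=C(C)C)CCC(=O)CC(=O)OC
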